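**Retrosynthetic overview**
1. Enabling feature: the oxane ring O1–C2–C3–C4–C5–C6 is the closed form of a δ-hydroxy ketone. C3 is α to the masked ketone C2 and C6 carries the ring oxygen, so C3 and C6 are the two olefinic carbons of a β-hydroxy enone (formylacetone enol) and C4–C5 is a vinyl group.
2. Key disconnection: a de Mayo union (enol–alkene [2+2], then retro-aldol of the cyclobutanol) of formylacetone enol with but-3-enoic acid forms C3–C4 and C6–C5 in one operation and gives the C1–C8 skeleton as a γ-lactol-lactone.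
3. Stereochemistry: C5 is planarised (butenolide) and reset by asymmetric hydrogenation; C7 (the C–Cl carbon) is then set from C5 by methylation and chlorination of the γ-lactone enolate.
4. Side chain: lactone → lactol → Takai bromo-olefination gives the (E)-bromovinyl group (C9) and frees the C6 hydroxyl.
5. Ring order: cyclobutane (formed and opened in the key step) → γ-lactol/γ-lactone (temporary) → dihydropyran enol ether → oxane hemiketal, with C3–Br set by axial protonation of a bromo enol ether.

Key step: step 1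

Atom names: ring O1, C2 (hemiketal carbon, bearing methyl C1), C3 (CHBr), C4, C5, C6 (OCH2); side chain C7 (C–Cl), C8, C9 (CHBr).
The enantiomer of the BINAP catalyst that gives the (S)-lactone 11 in step 4 is fixed in a first screen.

**Route**

Step 1
Reactants: 1 but-3-enoic acid; 2 4,4-dimethoxybutan-2-one
Product: 6 5-hydroxy-4-(3-oxobutyl)oxolan-2-one (racemic; both lactol epimers), via formylacetone enol 3 (not isolated), via cyclobutanol photoadduct 4 (not isolated), via keto aldehyde acid 5 (not isolated)
Conditions: 2, 1 M HCl, 0 °C, extraction into CH2Cl2; then 1 (6 equiv), hν (medium-pressure Hg lamp, Pyrex), CH2Cl2, 5 °C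
Reagents that add atoms: water, O
Why: De Mayo reaction: the hydrogen-bonded cis-enol 3 (C3=C6, C6 bearing OH) is excited and adds through a triplet 1,4-biradical across the vinyl group C4=C5 of 1 to give cyclobutanol 4, so C3–C4 and C6–C5 form in the same photochemical event; the strained β-hydroxy ketone then opens by retro-aldol cleavage of the old enol bond C3–C6 to keto aldehyde 5, whose formyl group is trapped by the γ-carboxyl as lactol-lactone 6. The closest known reaction type is the de Mayo photocycloaddition of enolised β-diketones and α-formyl ketones with simple alkenes. Rings: the cyclobutane closes by stepwise [2+2] biradical combination and is opened again in the flask; the five-membered lactol-lactone closes by 5-exo-trig addition of the carboxyl oxygen to the aldehyde. The new stereocentres (C5, the lactol carbon, transiently C3 and C6) form without control and need none, because C5 is planarised in step 2 and reset in step 4. The selectivity needed is head-to-tail orientation (oxygen-bearing C6 to the substituted alkene carbon C5, C3 to the CH2 terminus C4), the usual orientation of monoalkyl ethylenes with enone and enol chromophores (first bonding of C3 to the unhindered terminus gives the oxygen-stabilised C6 radical and the secondary C5 radical); chemoselectivity rests on 3 being the only species absorbing above 300 nm and on the excess of 1.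

Step 2
Reactants: 6 5-hydroxy-4-(3-oxobutyl)oxolan-2-one
Product: 9 4-(3-oxobutyl)furan-2(5H)-one, via lactol mesylate 7 (not isolated), via 4-(3-oxobutyl)furan-2(3H)-one 8 (not isolated)
Conditions: MsCl, Et3N, CH2Cl2, −20 °C to rt
Reagents that add atoms: none
Why: Dehydration of a γ-hydroxy-γ-lactone (pseudo acid): the anomeric mesylate 7 ionises and loses the C5 proton to give enol lactone 8, which Et3N isomerises through the 2-oxyfuran anion to the conjugated butenolide 9 (angelica-lactone type β,γ to α,β shift), so the uncontrolled C5 centre is erased on purpose.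

Step 3
Reactants: 9 4-(3-oxobutyl)furan-2(5H)-one
Product: 10 4-[2-(2-methyl-1,3-dioxolan-2-yl)ethyl]furan-2(5H)-one
Conditions: (Me3SiOCH2)2, Me3SiOTf (2 mol %), CH2Cl2, −78 to −20 °C
Reagents that add atoms: 1,2-bis(trimethylsilyloxy)ethane, C[Si](C)(C)OCCO[Si](C)(C)C
Why: Noyori acetalisation under aprotic conditions converts only the methyl ketone into the dioxolane (the butenolide is inert), masking C2 for the enolate, hydride and chromium steps that follow.

Step 4
Reactants: 10 4-[2-(2-methyl-1,3-dioxolan-2-yl)ethyl]furan-2(5H)-one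
Product: 11 (4S)-4-[2-(2-methyl-1,3-dioxolan-2-yl)ethyl]oxolan-2-one
Conditions: H2 (80 atm), Ru(OAc)2(BINAP) (1 mol %, enantiomer chosen for the drawn configuration of 11), CH2Cl2/MeOH, 50 °C
Reagents that add atoms: none
Why: Asymmetric hydrogenation of a β-substituted butenolide with a BINAP–ruthenium diacetate catalyst: the lactone carbonyl binds the metal and hydrogen is delivered to one enantioface of C5=C7, which sets C5 (4S in 11, the centre that becomes 5R in the target).

Step 5
Reactants: 11 (4S)-4-[2-(2-methyl-1,3-dioxolan-2-yl)ethyl]oxolan-2-one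
Product: 12 (3S,4S)-3-methyl-4-[2-(2-methyl-1,3-dioxolan-2-yl)ethyl]oxolan-2-one
Conditions: LiN(iPr)2, THF, −78 °C; MeI
Reagents that add atoms: iodomethane, CI
Why: Lactone enolate alkylation: the lithium enolate is methylated anti to the C5 side chain (1,2-induction in the five-membered ring) to give the trans lactone; this C7 configuration is not carried on, since C7 is planarised again in step 6.

Step 6
Reactants: 12 (3S,4S)-3-methyl-4-[2-(2-methyl-1,3-dioxolan-2-yl)ethyl]oxolan-2-one
Product: 13 (3S,4R)-3-chloro-3-methyl-4-[2-(2-methyl-1,3-dioxolan-2-yl)ethyl]oxolan-2-one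
Conditions: LiN(iPr)2, THF, −78 °C; C2Cl6, −78 °C
Reagents that add atoms: hexachloroethane, ClC(Cl)(Cl)C(Cl)(Cl)Cl
Why: Electrophilic chlorination of the tetrasubstituted lithium enolate: chlorine enters anti to the C5 substituent, so Cl is trans and methyl cis to the C5 chain, which is the 7S tertiary chloride of the target (1,2-induction by C5 in the γ-butyrolactone).

Step 7
Reactants: 13 (3S,4R)-3-chloro-3-methyl-4-[2-(2-methyl-1,3-dioxolan-2-yl)ethyl]oxolan-2-one
Product: 14 (3S,4R)-3-chloro-3-methyl-4-[2-(2-methyl-1,3-dioxolan-2-yl)ethyl]oxolan-2-ol (both anomers)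
Conditions: iBu2AlH (1.1 equiv), CH2Cl2, −78 °C
Reagents that add atoms: none
Why: Partial reduction of the lactone to the lactol (the tetrahedral aluminate is stable at −78 °C); ketal, tertiary chloride, C5 and C7 are untouched.

Step 8
Reactants: 14 (3S,4R)-3-chloro-3-methyl-4-[2-(2-methyl-1,3-dioxolan-2-yl)ethyl]oxolan-2-ol
Product: 15 (2R,3S,4E)-5-bromo-3-chloro-3-methyl-2-[2-(2-methyl-1,3-dioxolan-2-yl)ethyl]pent-4-en-1-ol
Conditions: CrBr2 (6 equiv), CHBr3 (2 equiv), THF, 0 °C to rt
Reagents that add atoms: bromoform, BrC(Br)Br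
Why: Takai olefination: the ring-opened hydroxy aldehyde form of 14 reacts with the geminal dichromium species from CHBr3 and divalent chromium to give the (E)-bromoalkene (CrBr2 rather than CrCl2 avoids halide exchange), C7 has no α-hydrogen to epimerise, and the C6 hydroxyl is set free.

Step 9
Reactants: 15 (2R,3S,4E)-5-bromo-3-chloro-3-methyl-2-[2-(2-methyl-1,3-dioxolan-2-yl)ethyl]pent-4-en-1-ol
Product: 18 (3R)-3-[(2S,3E)-4-bromo-2-chlorobut-3-en-2-yl]-6-methyl-3,4-dihydro-2H-pyran, via hydroxy ketone 16 (not isolated), via hemiketal 17 (not isolated)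
Conditions: pyridinium p-toluenesulfonate, THF/H2O, 45 °C; then pyridinium p-toluenesulfonate, benzene, 4 Å MS, 70 °C
Reagents that add atoms: none
Why: Mild acid-catalysed ketal hydrolysis gives δ-hydroxy ketone 16, which closes (6-exo-trig) to hemiketal 17 and is dehydrated to the more stable endocyclic enol ether 18 (cyclodehydration of a 6-hydroxy-2-ketone); no stereocentre is touched.

Step 10
Reactants: 18 (3R)-3-[(2S,3E)-4-bromo-2-chlorobut-3-en-2-yl]-6-methyl-3,4-dihydro-2H-pyran
Product: 20 (3R)-5-bromo-3-[(2S,3E)-4-bromo-2-chlorobut-3-en-2-yl]-6-methyl-3,4-dihydro-2H-pyran, via dibromide 19 (not isolated)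
Conditions: Br2 (1.0 equiv), CH2Cl2, −78 °C; Et3N, −78 °C to rt
Reagents that add atoms: bromine, BrBr
Why: Bromination–dehydrobromination of an enol ether: bromine adds to the electron-rich C2=C3 bond (the bromovinyl group is too electron-poor to compete), the anomeric bromide of 19 ionises and Et3N removes the C3 proton to give the 3-bromo enol ether, the known route from dihydropyrans to 5-bromo-3,4-dihydro-2H-pyrans; C3 stays planar.

Step 11
Reactants: 20 (3R)-5-bromo-3-[(2S,3E)-4-bromo-2-chlorobut-3-en-2-yl]-6-methyl-3,4-dihydro-2H-pyran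
Product: 21 (2R,3S,5R)-3-bromo-5-[(2S,3E)-4-bromo-2-chlorobut-3-en-2-yl]-2-methyloxan-2-ol (target)
Conditions: 0.5 M HCl, THF/H2O, 0 °C
Reagents that add atoms: water, O
Why: Acid-catalysed hydration of the bromo enol ether: stereoelectronically controlled axial protonation at C3 of the half-chair with the C5 side chain pseudo-equatorial puts H axial and Br equatorial (3S, cis to the C5 substituent), and water then adds axially to the C2 oxocarbenium ion (anomeric effect, also the thermodynamic anomer) to give the 2R hemiketal.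

**Compound list**
1 | but-3-enoic acid | C=CCC(=O)O | starting material
2 | 4,4-dimethoxybutan-2-one | CC(=O)CC(OC)OC | starting material
3 | (Z)-4-hydroxybut-3-en-2-one (formylacetone enol) | CC(=O)/C=C\O | intermediate (not isolated)
4 | 2-(3-acetyl-2-hydroxycyclobutyl)acetic acid (stereoisomer mixture) | CC(=O)C1CC(CC(=O)O)C1O | intermediate (not isolated)
5 | 3-formyl-6-oxoheptanoic acid (racemic) | CC(=O)CCC(C=O)CC(=O)O | intermediate (not isolated)
6 | 5-hydroxy-4-(3-oxobutyl)oxolan-2-one (racemic, both lactol epimers) | CC(=O)CCC1CC(=O)OC1O | intermediate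
7 | 5-oxo-3-(3-oxobutyl)oxolan-2-yl methanesulfonate | CC(=O)CCC1CC(=O)OC1OS(C)(=O)=O | intermediate (not isolated)
8 | 4-(3-oxobutyl)furan-2(3H)-one | CC(=O)CCC1=COC(=O)C1 | intermediate (not isolated)
9 | 4-(3-oxobutyl)furan-2(5H)-one | CC(=O)CCC1=CC(=O)OC1 | intermediate
10 | 4-[2-(2-methyl-1,3-dioxolan-2-yl)ethyl]furan-2(5H)-one | CC1(CCC2=CC(=O)OC2)OCCO1 | intermediate
11 | (4S)-4-[2-(2-methyl-1,3-dioxolan-2-yl)ethyl]oxolan-2-one | O=C1C[C@H](CCC2(C)OCCO2)CO1 | intermediate
12 | (3S,4S)-3-methyl-4-[2-(2-methyl-1,3-dioxolan-2-yl)ethyl]oxolan-2-one | O=C1[C@@H](C)[C@H](CCC2(C)OCCO2)CO1 | intermediate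
13 | (3S,4R)-3-chloro-3-methyl-4-[2-(2-methyl-1,3-dioxolan-2-yl)ethyl]oxolan-2-one | O=C1[C@@](C)(Cl)[C@H](CCC2(C)OCCO2)CO1 | intermediate
14 | (3S,4R)-3-chloro-3-methyl-4-[2-(2-methyl-1,3-dioxolan-2-yl)ethyl]oxolan-2-ol (both anomers) | OC1[C@@](C)(Cl)[C@H](CCC2(C)OCCO2)CO1 | intermediate
15 | (2R,3S,4E)-5-bromo-3-chloro-3-methyl-2-[2-(2-methyl-1,3-dioxolan-2-yl)ethyl]pent-4-en-1-ol | C[C@@](Cl)(/C=C/Br)[C@@H](CO)CCC1(C)OCCO1 | intermediate
16 | (5R,6S,7E)-8-bromo-6-chloro-5-(hydroxymethyl)-6-methyloct-7-en-2-one | C[C@@](Cl)(/C=C/Br)[C@@H](CO)CCC(C)=O | intermediate (not isolated)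
17 | (5R)-5-[(2S,3E)-4-bromo-2-chlorobut-3-en-2-yl]-2-methyloxan-2-ol (both anomers) | C[C@@](Cl)(/C=C/Br)[C@H]1COC(C)(O)CC1 | intermediate (not isolated)
18 | (3R)-3-[(2S,3E)-4-bromo-2-chlorobut-3-en-2-yl]-6-methyl-3,4-dihydro-2H-pyran | C[C@@](Cl)(/C=C/Br)[C@H]1COC(C)=CC1 | intermediate
19 | (5R)-2,3-dibromo-5-[(2S,3E)-4-bromo-2-chlorobut-3-en-2-yl]-2-methyloxane (mixture at C2 and C3) | C[C@@](Cl)(/C=C/Br)[C@H]1COC(C)(Br)C(Br)C1 | intermediate (not isolated)
20 | (3R)-5-bromo-3-[(2S,3E)-4-bromo-2-chlorobut-3-en-2-yl]-6-methyl-3,4-dihydro-2H-pyran | C[C@@](Cl)(/C=C/Br)[C@H]1COC(C)=C(Br)C1 | intermediate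
21 | (2R,3S,5R)-3-bromo-5-[(2S,3E)-4-bromo-2-chlorobut-3-en-2-yl]-2-methyloxan-2-ol | C[C@@](Cl)(/C=C/Br)[C@H]1CO[C@@](C)(O)[C@@H](Br)C1 | target

**Step count and risks**
Total step count: 11. Longest linear sequence: 11 steps (from 1 and 2 to 21).

Steps most likely to fail:

Step 1. Poor head-to-tail regioselectivity of the intermolecular photocycloaddition, or self-condensation of enol 3 before it is excited. The fallback tethers the two partners and sets out from 1: conjugate addition of the acid to but-3-yn-2-one (1,4-diazabicyclo[2.2.2]octane, 5 mol %, CH2Cl2, 0 °C) should give (E)-3-oxobut-1-en-1-yl but-3-enoate F1. Irradiation (350 nm, MeCN/acetone) should close racemic cis-fused 7-acetyl-2-oxabicyclo[3.2.0]heptan-3-one F2 by intramolecular enone–alkene [2+2]; the three-atom ester tether forces the five-membered ring first (C6–C5), then C3–C4. Hydrolysis with 2 M HCl in THF at 45 °C (lactone opening, retro-aldol of the cyclobutanol, lactol closure) comes back to the route at 6.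

Step 8. The ring–chain equilibrium may keep the hindered α-chloro aldehyde masked as the lactol, so that olefination is slow and reduction of the C–Cl bond by divalent chromium competes. The fallback sets out from 13 and uses an aldehyde that cannot close. MeNH(OMe)·HCl with Me3Al should open the lactone to (2S,3R)-2-chloro-3-(hydroxymethyl)-N-methoxy-N,2-dimethyl-5-(2-methyl-1,3-dioxolan-2-yl)pentanamide F3. Silylation (TBSOTf, 2,6-lutidine) should give (2S,3R)-3-{[tert-butyl(dimethyl)silyl]oxymethyl}-2-chloro-N-methoxy-N,2-dimethyl-5-(2-methyl-1,3-dioxolan-2-yl)pentanamide F4. iBu2AlH at −78 °C should give (2S,3R)-3-{[tert-butyl(dimethyl)silyl]oxymethyl}-2-chloro-2-methyl-5-(2-methyl-1,3-dioxolan-2-yl)pentanal F5. Olefination of this free aldehyde (CHBr3, CrBr2) should give tert-butyl{[(2R,3S,4E)-5-bromo-3-chloro-3-methyl-2-[2-(2-methyl-1,3-dioxolan-2-yl)ethyl]pent-4-en-1-yl]oxy}dimethylsilane F6, and Bu4NF comes back to the route at 15.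

Step 11. Poor facial selectivity in the protonation at C3, or ionisation of the tertiary allylic chloride in aqueous acid. Bromination under equilibrating conditions is the less reliable alternative: the cis (3S) and trans (3R) bromohydrins should be close in energy, and kinetic bromination of 18 should give the trans isomer. The fallback sets out from 18: NBS in THF/H2O should give the trans-diaxial bromohydrin (2R,3R,5R)-3-bromo-5-[(2S,3E)-4-bromo-2-chlorobut-3-en-2-yl]-2-methyloxan-2-ol F7. Brief treatment with catalytic HBr in AcOH should equilibrate C3 through the enol of the open-chain α-bromo ketone; 21 is separated by chromatography and F7 is resubjected, so the route is rejoined at 21.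

Further compounds
F1 | step 1 | (E)-3-oxobut-1-en-1-yl but-3-enoate | CC(=O)/C=C/OC(=O)CC=C
F2 | step 1 | 7-acetyl-2-oxabicyclo[3.2.0]heptan-3-one (racemic, cis-fused, acetyl epimers) | CC(=O)C1C[C@@H]2CC(=O)O[C@H]12
F3 | step 8 | (2S,3R)-2-chloro-3-(hydroxymethyl)-N-methoxy-N,2-dimethyl-5-(2-methyl-1,3-dioxolan-2-yl)pentanamide | CON(C)C(=O)[C@@](C)(Cl)[C@@H](CO)CCC1(C)OCCO1
F4 | step 8 | (2S,3R)-3-{[tert-butyl(dimethyl)silyl]oxymethyl}-2-chloro-N-methoxy-N,2-dimethyl-5-(2-methyl-1,3-dioxolan-2-yl)pentanamide | CON(C)C(=O)[C@@](C)(Cl)[C@@H](CO[Si](C)(C)C(C)(C)C)CCC1(C)OCCO1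
F5 | step 8 | (2S,3R)-3-{[tert-butyl(dimethyl)silyl]oxymethyl}-2-chloro-2-methyl-5-(2-methyl-1,3-dioxolan-2-yl)pentanal | O=C[C@@](C)(Cl)[C@@H](CO[Si](C)(C)C(C)(C)C)CCC1(C)OCCO1
F6 | step 8 | tert-butyl{[(2R,3S,4E)-5-bromo-3-chloro-3-methyl-2-[2-(2-methyl-1,3-dioxolan-2-yl)ethyl]pent-4-en-1-yl]oxy}dimethylsilane | C[C@@](Cl)(/C=C/Br)[C@@H](CO[Si](C)(C)C(C)(C)C)CCC1(C)OCCO1
F7 | step 11 | (2R,3R,5R)-3-bromo-5-[(2S,3E)-4-bromo-2-chlorobut-3-en-2-yl]-2-methyloxan-2-ol | C[C@@](Cl)(/C=C/Br)[C@H]1CO[C@@](C)(O)[C@H](Br)C1
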